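**Retrosynthesis**
1. The target comes from a late-stage photochemical dehydrogenative β-hydroxymethylation (methanol as the CH2OH source) of a 4-unsubstituted (5R)-5-alkylbutenolide, which is made from the saturated lactone by α-selenation and oxidative elimination.
2. The saturated lactone comes from a Ni/photoredox cross-electrophile coupling of the chiral-pool tosylate (S)-5-(tosyloxymethyl)-γ-butyrolactone with a (Z)-vinyl iodide. The only stereocenter therefore comes from that tosylate.
3. The (Z)-vinyl iodide comes from Cu-catalysed carbomagnesiation of propargyl alcohol with a homoallylic (E)-Grignard, which in turn comes from a Julia–Johnson cyclopropylcarbinol opening of dihydro-β-ionone.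
4. No ring is formed in the route. The cyclohexene ring and the lactone ring are already present in the starting materials, and the butenolide C=C is created last.

**Assumptions:** (6Z) is taken as the Z trisubstituted CH2OH-bearing alkene, with CH2OH cis to the CH2–C5 carbon, exactly as drawn in the SMILES. The C5 center is (R), which corresponds to the (S)-lactone tosylate. That tosylate is commercial (L-glutamic acid derived).

## Route

**Step 1**
Reactants: 1 (dihydro-β-ionone, 4-(2,6,6-trimethylcyclohex-1-en-1-yl)butan-2-one); 2 (cyclopropylmagnesium bromide)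
Product: 3 (2-cyclopropyl-4-(2,6,6-trimethylcyclohex-1-en-1-yl)butan-2-ol)
Conditions: 2 (1.5 equiv), CeCl3 (1.5 equiv), THF, −78 → 0 °C
Reagents that add atoms: cyclopropylmagnesium bromide, Br[Mg]C1CC1
Why: Organocerium-assisted 1,2-addition to the enolizable methyl ketone gives the tertiary cyclopropylcarbinol. The new carbinol stereocenter is racemic and is destroyed in step 2.

**Step 2**
Reactants: 3; 4 (hydrogen bromide)
Product: 5 (2-[(E)-6-bromo-3-methylhex-3-en-1-yl]-1,3,3-trimethylcyclohex-1-ene)
Conditions: 48% aq HBr (2 equiv), CH2Cl2, 0 °C, 20 min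
Reagents that add atoms: HBr, Br
Why: Julia–Johnson cyclopropylcarbinyl-cation ring opening delivers the homoallylic bromide, and the E trisubstituted alkene (about 9:1 E:Z) is set by the preferred bisected-cation geometry. The short reaction time spares the tetrasubstituted ring alkene.

**Step 3**
Reactants: 5; 6 (propargyl alcohol, prop-2-yn-1-ol); 7 (iodine)
Product: 8 ((Z)-3-iodo-2-[(E)-4-methyl-6-(2,6,6-trimethylcyclohex-1-en-1-yl)hex-3-en-1-yl]prop-2-en-1-ol)
Conditions: (i) 5, Mg, THF, 40 °C; (ii) RMgBr (3 equiv), 6 (1 equiv), CuI (10 mol%), THF, 0 → 25 °C, 12 h; (iii) I2 (2.5 equiv), −78 °C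
Reagents that add atoms: I2, II
Why: Cu-catalysed carbomagnesiation of propargyl alcohol (Duboudin-type) puts R on C2 and Mg on C3 cis to the CH2OMgX through a five-membered oxa-magnesacycle. Iodinolysis with retention gives the Z-vinyl iodide with CH2OH cis to I. That is the Z geometry required at C6 of the target.

**Step 4**
Reactants: 8; 9 ((S)-5-(tosyloxymethyl)dihydrofuran-2(3H)-one, chiral-pool, from L-glutamic acid)
Product: 10 ((5S)-5-[(2Z,6E)-3-(hydroxymethyl)-7-methyl-9-(2,6,6-trimethylcyclohex-1-en-1-yl)nona-2,6-dien-1-yl]oxolan-2-one)
Conditions: 9 (1.5 equiv), 8 (1 equiv), [Ir{dF(CF3)ppy}2(dtbbpy)]PF6 (1 mol%), NiCl2·glyme (10 mol%), dtbbpy (10 mol%), (Me3Si)3SiH (1.5 equiv), NaI (3 equiv), 2,6-lutidine (2 equiv), DME/DMA, blue LEDs, 25 °C, 24 h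
Reagents that add atoms: none
Why: NaI converts the tosylate in situ to the primary iodide. Silyl-radical halogen abstraction gives the primary radical, which is captured by the Ni(II)–vinyl species from the vinyl iodide (Ni/photoredox cross-electrophile coupling). The alkene geometry is retained, and the C5 stereocenter is untouched because no base strong enough to deprotonate it is present. The lactone is kept saturated so that the radical cannot undergo 3-exo cyclisation or 1,2-vinyl shift onto a ring C=C.

**Step 5**
Reactants: 10; 11 (benzeneselenenyl chloride)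
Product: 12 ((5R)-5-[(2Z,6E)-3-(hydroxymethyl)-7-methyl-9-(2,6,6-trimethylcyclohex-1-en-1-yl)nona-2,6-dien-1-yl]-3-(phenylselanyl)oxolan-2-one, C3 epimers)
Conditions: LDA (2.3 equiv), THF, −78 °C, 1 h; then 11 (1.05 equiv), −78 → 0 °C
Reagents that add atoms: PhSeCl, Cl[Se]c1ccccc1
Why: The lactone enolate is selenated at the α-carbon (the alkoxide is masked as its lithium salt). C5–H is not acidic in the saturated lactone, so C5 is not epimerised, and the new C3 center is discarded in step 6.

**Step 6**
Reactants: 12
Product: 13 ((5R)-5-[(2Z,6E)-3-(hydroxymethyl)-7-methyl-9-(2,6,6-trimethylcyclohex-1-en-1-yl)nona-2,6-dien-1-yl]furan-2(5H)-one)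
Conditions: NaIO4 (1.5 equiv), NaHCO3, THF/H2O 3:1, 0 → 25 °C, 3 h
Reagents that add atoms: none
Why: Selenide oxidation followed by selenoxide syn-elimination can only go toward C4, giving the α,β-butenolide. Periodate avoids the alkene epoxidation that H2O2/PhSe(O)OH can cause.

**Step 7**
Reactants: 13; 14 (methanol)
Product: 15 (target, (6Z)-neomanoalide)
Conditions: TBADT (2 mol%), Co(dmgH)2pyCl (5 mol%), MeOH/MeCN 1:1 (13 at 0.02 M), 390 nm LEDs, 25 °C, N2, 16 h
Reagents that add atoms: methanol, CO (adds the C4–CH2OH)
Why: Proposed new method: excited decatungstate abstracts H from MeOH to give the nucleophilic •CH2OH radical, which adds to the butenolide β-carbon (C4) in a polarity-matched Giese step; the resulting α-carbonyl radical then loses the β-H (C4–H) to Co(II), as in catalytic chain transfer, and the Co(III)–H releases H2, so C4–H and CH3OH couple with loss of H2 (closest known reaction: decatungstate/cobaloxime dehydrogenative Heck-type coupling). MeOH as solvent outcompetes the substrate's own C–H bonds (including C5–H) as the HAT donor, the electron-rich alkenes do not trap the nucleophilic radical, and C5 is not touched.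

## Compound list

1 | dihydro-β-ionone | CC(=O)CCC1=C(C)CCCC1(C)C | starting material
2 | cyclopropylmagnesium bromide | Br[Mg]C1CC1 | starting material
3 | 2-cyclopropyl-4-(2,6,6-trimethylcyclohex-1-en-1-yl)butan-2-ol | CC(O)(CCC1=C(C)CCCC1(C)C)C2CC2 | intermediate
4 | hydrogen bromide | Br | starting material
5 | (E)-homoallylic bromide | BrCC/C=C(/CCC1=C(C)CCCC1(C)C)C | intermediate
6 | propargyl alcohol | C#CCO | starting material
7 | iodine | II | starting material
8 | (Z)-vinyl iodide | OC/C(=C\I)CC/C=C(/CCC1=C(C)CCCC1(C)C)C | intermediate
9 | (S)-5-(tosyloxymethyl)dihydrofuran-2(3H)-one | Cc1ccc(cc1)S(=O)(=O)OC[C@H]2OC(=O)CC2 | starting material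
10 | saturated lactone (coupling product) | CC1=C(CC/C(C)=C/CC/C(=C/C[C@H]2OC(=O)CC2)CO)C(C)(C)CCC1 | intermediate
11 | benzeneselenenyl chloride | Cl[Se]c1ccccc1 | starting material
12 | α-phenylselanyl lactone | CC1=C(CC/C(C)=C/CC/C(=C/C[C@H]2OC(=O)C([Se]c3ccccc3)C2)CO)C(C)(C)CCC1 | intermediate
13 | 4-unsubstituted (5R)-butenolide | CC1=C(CC/C(C)=C/CC/C(=C/C[C@H]2OC(=O)C=C2)CO)C(C)(C)CCC1 | intermediate
14 | methanol | CO | starting material
15 | (6Z)-neomanoalide | CC1=C(CC/C(C)=C/CC/C(=C/C[C@H]2OC(=O)C=C2CO)CO)C(C)(C)CCC1 | target

## Summary

**Total steps:** 7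
**Longest linear sequence:** 7 (1 → 3 → 5 → 8 → 10 → 12 → 13 → 15; tosylate 9 joins at step 4)

**Three steps most likely to fail**
1. **Step 7 (proposed new dehydrogenative hydroxymethylation).** The α-carbonyl radical may be reduced to the saturated Giese adduct instead of dehydrogenated, or HAT at C5–H may erode ee.
   - Fallback (known chemistry): stepwise benzophenone/MeOH/hν Giese hydroxymethylation of 13 to the trans-4-(hydroxymethyl)lactone, then repeat the step 5–6 selenation/periodate elimination to give 15.
2. **Step 4 (cross-electrophile coupling).** Silyl radicals may reduce the vinyl iodide or hydrosilylate the trisubstituted alkenes, and a hindered primary radical can give low yield.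
   - Fallback: do not quench the vinylmagnesium alkoxide from step 3 with I2. Transmetalate it with CuI/LiBr and alkylate it (polar SN2) with (S)-5-(iodomethyl)lactone made from 9 and NaI.
3. **Step 6 (selenoxide elimination in the presence of three alkenes and a free allylic alcohol).** PhSeOH addition or epoxidation may compete.
   - Fallback: change the chiral starting material to 2-deoxy-D-ribono-1,4-lactone. Convert its primary OH to the iodide, couple it with TBS-protected 8 as in step 4, and form the butenolide by E1cB dehydration of the β-OH (MsCl/Et3N, then DBU). Then carry on to the step 7 substrate.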